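**Retrosynthetic overview** (atom labels C4a, C5, C6, C7, C8, C8a are the quinoline locants of the target and are used for the same atoms in every intermediate)
- The N-oxide is put on last with a peracid; C5 is set just before that by iridium-catalysed asymmetric hydrogenation of a C5=C6 double bond in a 7,8-dihydroquinoline.
- That dihydroquinoline is cut at C6–C7 and C4a–C5 at once: a primary radical at C7, released by decarboxylation of an N-(acyloxy)phthalimide, adds to 7-phenylhept-1-yne and the resulting vinyl radical closes onto the pyridine. The carbocycle is the only ring formed, and it is formed last, on the finished pyridine ring.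
- Enabling feature: in the pyridine ring the α-carbon C8a carries the two-carbon arm C8–C7, and its neighbour, the β-carbon C4a, is the only ring carbon that bears hydrogen. C7–C8–C8a–C4a is thus a four-atom unit whose ends take up the alkyne carbons C6 and C5.
- The arm comes from a Minisci alkylation of 3,4-dimethoxy-2-methylpyridine with monomethyl succinate; the alkyne comes from (5-bromopentyl)benzene and lithium acetylide.

Key step: step 5

Assumption: the SMILES string is read as the (5R)-enantiomer (CIP order at C5: C4a > C6 > side-chain CH2 > H), and 3,4-dimethoxy-2-methylpyridine is taken as purchasable (its N-oxide, a bulk intermediate, would give it with PCl3 if not).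

Step 1
Reactants: 1 (5-bromopentyl)benzene
Product: 2 7-phenylhept-1-yne (hept-6-yn-1-ylbenzene)
Conditions: lithium acetylide–ethylenediamine complex (1.5 equiv), DMSO, 10 °C to rt
Reagents that add atoms: lithium acetylide–ethylenediamine complex, [Li+].[C-]#C.NCCN
Why: SN2 alkylation of lithium acetylide by an unhindered primary bromide in DMSO is a standard route to terminal alkynes, and the ethylenediamine complex suppresses dialkylation; no stereocentre is formed.

Step 2
Reactants: 3 3,4-dimethoxy-2-methylpyridine; 4 monomethyl succinate (4-methoxy-4-oxobutanoic acid, 3 equiv)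
Product: 5 methyl 3-(4,5-dimethoxy-6-methylpyridin-2-yl)propanoate
Conditions: AgNO3 (20 mol %), (NH4)2S2O8 (2.5 equiv), TFA (1.2 equiv), MeCN/H2O, 60 °C
Reagents that add atoms: none
Why: Minisci reaction: the nucleophilic 2-(methoxycarbonyl)ethyl radical made by silver-mediated oxidative decarboxylation of 4 should attack the protonated pyridine at C8a, the only unsubstituted α or γ position, so that a single mono-alkylated product is expected.

Step 3
Reactants: 5 methyl 3-(4,5-dimethoxy-6-methylpyridin-2-yl)propanoate
Product: 7 3-(4,5-dimethoxy-6-methylpyridin-2-yl)propanoic acid, via lithium carboxylate 6 (not isolated)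
Conditions: LiOH·H2O (2 equiv), THF/H2O, rt; then 1 M HCl to pH 5
Reagents that add atoms: lithium hydroxide, [Li+].[OH-]
Why: Saponification of an unhindered methyl ester by hydroxide gives the lithium carboxylate 6, and acidification to the isoelectric point releases the amphoteric acid without touching the aryl methyl ethers.

Step 4
Reactants: 7 3-(4,5-dimethoxy-6-methylpyridin-2-yl)propanoic acid
Product: 8 1,3-dioxoisoindolin-2-yl 3-(4,5-dimethoxy-6-methylpyridin-2-yl)propanoate
Conditions: N-hydroxyphthalimide (1.1 equiv), N,N'-diisopropylcarbodiimide (1.1 equiv), DMAP (10 mol %), CH2Cl2, 0 °C to rt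
Reagents that add atoms: N-hydroxyphthalimide, O=C1c2ccccc2C(=O)N1O
Why: Steglich-type carbodiimide esterification with DMAP as acyl-transfer catalyst is the standard entry to redox-active N-(acyloxy)phthalimides and is compatible with the hindered, weakly nucleophilic pyridine nitrogen.

Step 5
Reactants: 8 1,3-dioxoisoindolin-2-yl 3-(4,5-dimethoxy-6-methylpyridin-2-yl)propanoate; 2 7-phenylhept-1-yne (5 equiv)
Product: 12 3,4-dimethoxy-2-methyl-5-(5-phenylpentyl)-7,8-dihydroquinoline, via primary alkyl radical 9 (not isolated), via vinyl radical 10 (not isolated), via azacyclohexadienyl radical 11 (not isolated)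
Conditions: fac-Ir(ppy)3 (2 mol %), MeCN (0.2 M in 8), blue LEDs (450 nm), argon, rt
Reagents that add atoms: none
Why: Proposed new method: the excited photocatalyst fac-Ir(ppy)3 should transfer one electron to the N-(acyloxy)phthalimide 8, which loses phthalimide anion and CO2 to give the primary radical 9 at C7; 9 adds to the unsubstituted terminus of alkyne 2 (C6–C7 bond), the α-alkyl vinyl radical 10 at C5 closes onto the β-carbon C4a of the pyridine (C4a–C5 bond), and the azacyclohexadienyl radical 11 is oxidised by the tetravalent iridium complex and deprotonated by phthalimide anion, so the cycle is redox-neutral. The closest known reaction types are the Mn(OAc)3-mediated oxidative radical annulation of 2-benzylmalonates with alkynes to 1,2-dihydronaphthalenes and photoredox decarboxylative alkylation–cyclisation cascades of N-(acyloxy)phthalimides with alkynes; new here are the unstabilised primary radical, the unactivated 1-alkyne and a pyridine β-carbon as the ring-closing site. The carbocycle closes in a six-membered mode in which the vinyl radical attacks the ring carbon ortho to the tether (radical at C5, attack on C4a, the atoms C6, C7 and C8 between them, the C5=C6 bond inside the new ring), a homolytic aromatic substitution. No stereocentre is formed; the step delivers the C5=C6 alkene on which step 6 sets C5. It needs addition at the CH terminus of the alkyne, which the steric bias of a 1-alkyne secures, and ortho rather than ipso ring closure, which is secured because C4a is the only C–H position of the pyridine ring and six-membered ortho closure is the established course for vinyl radicals held three atoms from an arene; the fivefold excess of alkyne at high concentration and the absence of acid (no activation of the α-carbon C8a) are meant to offset the slow addition of a nucleophilic alkyl radical to an unactivated triple bond.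

Step 6
Reactants: 12 3,4-dimethoxy-2-methyl-5-(5-phenylpentyl)-7,8-dihydroquinoline
Product: 13 (5R)-3,4-dimethoxy-2-methyl-5-(5-phenylpentyl)-5,6,7,8-tetrahydroquinoline
Conditions: H2 (50 bar), [Ir(cod)(L)]BArF (2 mol %; L = ThrePHOX-type chiral phosphinite–oxazoline, BArF = B[3,5-(CF3)2C6H3]4), CH2Cl2, rt
Reagents that add atoms: none
Why: Iridium-catalysed asymmetric hydrogenation of an unfunctionalised trisubstituted cyclic alkene of the 1-alkyl-3,4-dihydronaphthalene type, the substrate class for which cationic monovalent iridium complexes of chiral P,N ligands are established: the ligand differentiates the two faces of the C5=C6 bond and so sets C5, the ligand antipode (both are available) being chosen in a trial run to give the (5R) product, while the pyridine nitrogen, flanked by the 2-methyl group and C8, should be too hindered to block the catalyst.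

Step 7
Reactants: 13 (5R)-3,4-dimethoxy-2-methyl-5-(5-phenylpentyl)-5,6,7,8-tetrahydroquinoline
Product: 14 (5R)-3,4-dimethoxy-2-methyl-5-(5-phenylpentyl)-5,6,7,8-tetrahydroquinoline 1-oxide
Conditions: mCPBA (1.2 equiv), CH2Cl2, 0 °C to rt
Reagents that add atoms: mCPBA (3-chloroperoxybenzoic acid), OOC(=O)c1cccc(Cl)c1
Why: Peracid N-oxidation of an electron-rich 2,6-dialkylpyridine is a standard reaction that touches neither the saturated stereocentre C5 nor the ethers or the phenyl ring.

**Compound list**
1 | (5-bromopentyl)benzene | BrCCCCCc1ccccc1 | starting material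
2 | 7-phenylhept-1-yne (hept-6-yn-1-ylbenzene) | C#CCCCCCc1ccccc1 | intermediate
3 | 3,4-dimethoxy-2-methylpyridine | COc1ccnc(C)c1OC | starting material
4 | monomethyl succinate (4-methoxy-4-oxobutanoic acid) | COC(=O)CCC(=O)O | starting material
5 | methyl 3-(4,5-dimethoxy-6-methylpyridin-2-yl)propanoate | COC(=O)CCc1cc(OC)c(OC)c(C)n1 | intermediate
6 | lithium 3-(4,5-dimethoxy-6-methylpyridin-2-yl)propanoate (not isolated) | [Li+].[O-]C(=O)CCc1cc(OC)c(OC)c(C)n1 | intermediate
7 | 3-(4,5-dimethoxy-6-methylpyridin-2-yl)propanoic acid | OC(=O)CCc1cc(OC)c(OC)c(C)n1 | intermediate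
8 | 1,3-dioxoisoindolin-2-yl 3-(4,5-dimethoxy-6-methylpyridin-2-yl)propanoate | COc1cc(CCC(=O)ON2C(=O)c3ccccc3C2=O)nc(C)c1OC | intermediate
9 | 2-(4,5-dimethoxy-6-methylpyridin-2-yl)ethyl radical (radical at C7, not isolated) | [CH2]Cc1cc(OC)c(OC)c(C)n1 | intermediate
10 | 1-(4,5-dimethoxy-6-methylpyridin-2-yl)-9-phenylnon-3-en-4-yl radical (vinyl radical at C5, not isolated) | COc1cc(CCC=[C]CCCCCc2ccccc2)nc(C)c1OC | intermediate
11 | azacyclohexadienyl radical formed by C4a–C5 ring closure, hydrogen still on C4a (one resonance form drawn, not isolated) | COC1=C(OC)C(C)=N[C]2CCC=C(CCCCCc3ccccc3)C12 | intermediate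
12 | 3,4-dimethoxy-2-methyl-5-(5-phenylpentyl)-7,8-dihydroquinoline | COc1c(OC)c(C)nc2c1C(CCCCCc1ccccc1)=CCC2 | intermediate
13 | (5R)-3,4-dimethoxy-2-methyl-5-(5-phenylpentyl)-5,6,7,8-tetrahydroquinoline | COc1c(OC)c(C)nc2c1[C@H](CCCCCc1ccccc1)CCC2 | intermediate
14 | (5R)-3,4-dimethoxy-2-methyl-5-(5-phenylpentyl)-5,6,7,8-tetrahydroquinoline 1-oxide | COc1c(OC)c(C)[n+]([O-])c2c1[C@H](CCCCCc1ccccc1)CCC2 | target

**Step count**
Total steps: 7.
Longest linear sequence: 6 steps (3 → 5 → 7 → 8 → 12 → 13 → 14; steps 2 to 7). Step 1 is a one-step side branch to alkyne 2.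

**Steps most likely to fail**

Step 5 (proposed new method). The bimolecular addition of the unstabilised radical 9 to the unactivated alkyne may be too slow, so that reduction or dimerisation of the radical wins. The vinyl radical 10 may also be lost by 1,5-hydrogen transfer from its own chain, or by ipso attack at C8a followed by aryl migration. The fallback closes the ring by known ionic chemistry, sets out from 3 (and 1) and rejoins the route at 12. A Minisci alkylation of 3 with monomethyl glutarate under the conditions of step 2 would give methyl 4-(4,5-dimethoxy-6-methylpyridin-2-yl)butanoate F1. Electrophilic bromination at the only ring C–H (NBS, MeCN, dark) would give methyl 4-(3-bromo-4,5-dimethoxy-6-methylpyridin-2-yl)butanoate F2. Bromine–lithium exchange with n-BuLi in THF at −100 °C would give methyl 4-(3-lithio-4,5-dimethoxy-6-methylpyridin-2-yl)butanoate F3, which in a Parham cyclisation onto its ester would close the ring to 3,4-dimethoxy-2-methyl-7,8-dihydroquinolin-5(6H)-one F4. Addition of (5-phenylpentyl)magnesium bromide F5 (from 1 and Mg in THF; CeCl3 to suppress enolisation) would give the tertiary alcohol 3,4-dimethoxy-2-methyl-5-(5-phenylpentyl)-5,6,7,8-tetrahydroquinolin-5-ol F6. Acid-catalysed dehydration (TsOH, toluene, reflux) should then give the conjugated endocyclic alkene 12.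

Step 6. The catalyst may be inhibited by coordination of the pyridine nitrogen, and the peri methoxy group at C4 may slow the reaction and erode facial discrimination at the crowded alkene. The fallback replaces catalyst control by separation of enantiomers, sets out from 12 and rejoins at 13. Hydrogenation without a chiral catalyst (H2, Pd/C, EtOAc) would give racemic 3,4-dimethoxy-2-methyl-5-(5-phenylpentyl)-5,6,7,8-tetrahydroquinoline F7. Preparative supercritical-fluid chromatography on a chiral stationary phase would then give 13 and leave (5S)-3,4-dimethoxy-2-methyl-5-(5-phenylpentyl)-5,6,7,8-tetrahydroquinoline F8, which is set aside.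

Step 2. The electron-rich pyridinium may react sluggishly with the nucleophilic radical, and the persulfate may degrade substrate and product. The fallback attaches the arm by N-oxide-directed C–H alkenylation, sets out from 3 and rejoins at 5. Oxidation of 3 with mCPBA would give 3,4-dimethoxy-2-methylpyridine 1-oxide F9 (itself an article of commerce). A Fujiwara–Moritani-type oxidative alkenylation at C8a with methyl acrylate (Pd(OAc)2, Ag2CO3, pyridine, 1,4-dioxane, 100 °C) would give methyl (E)-3-(4,5-dimethoxy-6-methyl-1-oxidopyridin-1-ium-2-yl)prop-2-enoate F10. Hydrogenation over Pd/C in MeOH should reduce both the C=C bond and the N–O bond and give 5.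

**Further compounds**
F1 | step 5 | methyl 4-(4,5-dimethoxy-6-methylpyridin-2-yl)butanoate | COC(=O)CCCc1cc(OC)c(OC)c(C)n1
F2 | step 5 | methyl 4-(3-bromo-4,5-dimethoxy-6-methylpyridin-2-yl)butanoate | COC(=O)CCCc1nc(C)c(OC)c(OC)c1Br
F3 | step 5 | methyl 4-(3-lithio-4,5-dimethoxy-6-methylpyridin-2-yl)butanoate | COC(=O)CCCc1nc(C)c(OC)c(OC)c1[Li]
F4 | step 5 | 3,4-dimethoxy-2-methyl-7,8-dihydroquinolin-5(6H)-one | COc1c(OC)c(C)nc2c1C(=O)CCC2
F5 | step 5 | (5-phenylpentyl)magnesium bromide | Br[Mg]CCCCCc1ccccc1
F6 | step 5 | 3,4-dimethoxy-2-methyl-5-(5-phenylpentyl)-5,6,7,8-tetrahydroquinolin-5-ol (racemic) | COc1c(OC)c(C)nc2c1C(O)(CCCCCc1ccccc1)CCC2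
F7 | step 6 | racemic 3,4-dimethoxy-2-methyl-5-(5-phenylpentyl)-5,6,7,8-tetrahydroquinoline | COc1c(OC)c(C)nc2c1C(CCCCCc1ccccc1)CCC2
F8 | step 6 | (5S)-3,4-dimethoxy-2-methyl-5-(5-phenylpentyl)-5,6,7,8-tetrahydroquinoline | COc1c(OC)c(C)nc2c1[C@@H](CCCCCc1ccccc1)CCC2
F9 | step 2 | 3,4-dimethoxy-2-methylpyridine 1-oxide | COc1cc[n+]([O-])c(C)c1OC
F10 | step 2 | methyl (E)-3-(4,5-dimethoxy-6-methyl-1-oxidopyridin-1-ium-2-yl)prop-2-enoate | COC(=O)/C=C/c1cc(OC)c(OC)c(C)[n+]1[O-]
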